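The data were computed with made-up constants; scatter was added.

Early on, what does this flask say? Its first reading puts trapped intermediate beside product at a ratio of 1.30%, though a reading of 0.6% carries a scatter of 0.5 percentage points.

| setting | eta | flask |
|---|---|---|
| starting material | 10 mM | 10 mM |
| coupling partner | 11 mM | 11.0 mM |
| capture agent | 3 mM | 3.00 mM |
| free catalyst | 0.44 mM | 0.44 mM |
| second catalyst | 43 µM | 43 µM |
| impurity | 0.36 mM | 0.36 mM |
| remark | the very flask that is asked about, followed so far |  |
| time |  | 12 d |

eta run (percent of the starting material charged)

| time / d | trapped intermediate / % | product / % |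
|---|---|---|
| 0.208 | 0.6 | 46.1 |
| 0.333 | 0.3 | 63.0 |
| 0.417 | 1.4 | 71.0 |
| 0.625 | 1.9 | 82.6 |
| 1.04 | 2.2 | 92.2 |
| 1.67 | 3.0 | 97.0 |
| 2.50 | 3.2 | 97.2 |

(scatter of a reading: 0.5 percentage points)

1. share of trapped intermediate in trapped intermediate plus product at 30 min
2. share of trapped intermediate in trapped intermediate plus product at 12 h
3. share of trapped intermediate in trapped intermediate plus product at 12 d

Does that ratio hold? Not on these readings. Between 1.04 d and 1.67 d, trapped intermediate gains 0.8 points and product 4.8 points, a ratio of 16.7%, which is more than at the start.

What drifts? I assume that capture agent and coupling partner compete for one pool. By the last reading, the trapped amount has used 10.7% of the capture agent, so I hold that constant. Coupling partner starts at 1.10 of the starting-material charge and, reckoned from the product at the last reading, falls to 12.8% of it.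

So what is the rule? Let the opening ratio, a selectivity factor, be trapped intermediate gained per product gained while coupling partner stands at its charge. It grows as b/(b − P), where P is the product fraction, so the trapped fraction is the ratio times b ln(b/(b − P)). The last reading gives 1.35%, with that reading's scatter.

Your numbers? At 30 min, ahead of the first reading at 0.208 d, I use the opening ratio itself, so I say 1.33%. At 12 h, product read between the readings is 75.6%, the rule gives 1.73% trapped, and the share is 2.24%.

But the capture agent has room for 30.0% of the charge, so why no creep up to 12 d? At the last reading, trapped intermediate and product together stand at 100% of the charge, so I keep that reading's share, 3.19%.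

The forecast gives 1%, 1.9% and 3.5%, on a plateau that “suggests a stoichiometric limit”.

The flask gives 1.40%, 2.27% and 3.10%.

    starting material + free catalyst → free catalyst + open intermediate (k = 2100 L mol⁻¹ h⁻¹)
    coupling partner + second catalyst + open intermediate → second catalyst + product (k = 2.00 × 10⁶ L² mol⁻² h⁻¹)
    free catalyst + impurity → spent catalyst (k = 56000 L mol⁻¹ h⁻¹)
    open intermediate + capture agent → trapped intermediate (k = 4.40 L mol⁻¹ h⁻¹)

At 12.0 d this flask holds starting material at 0% and open intermediate at 0%, with 90% of the capture agent still there. Now carry the opening ratio to the neighbour flask charged with 4.4 mM of coupling partner, which makes coupling partner the limiting reagent at 44.0% of the starting material. Scaled by the charges, the ratio becomes 3.38%, a share of 3.27% at 30 min, and that neighbour flask gives 3.42%. At 12 d that neighbour flask has 0% of its coupling partner left, product at 44.0%, and a trapped share of 40.1%.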